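**Retrosynthetic overview**
- Numbering: ring B (butenolide) is O1 and C2–C5, and the chain runs from the ylidene CH (C6) to the CH2 on the furan (C18). The methyl-bearing stereocentres C7 and C11 are both S and sit on either side of the C8–C9–C10 tether. The C6–C12 segment is therefore C2-symmetric about C9. Both arms are one and the same (R)-3-silyloxy-2-methylpropyl iodide, and C9 is C2 of 1,3-dithiane, used twice as a carbanion (bonds C9–C10 and C8–C9).
- C5=C6 comes from aldol addition of C5-lithiated 4-methoxy-3-methylfuran-2(5H)-one to the C6 aldehyde, mesylate elimination to the Z-ylidene, and O-demethylation last.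
- C13–C14 comes from Pd-catalysed union of the (12E)-vinyl iodide (Takai olefination of the C12 aldehyde) with the (14E)-alkenylalane from methylalumination of 3-(pent-4-ynyl)furan. C17–C18 comes from 3-(bromomethyl)furan and a homopropargyl Grignard reagent.
- Rings: the furan (ring A) is bought intact in 3-furanmethanol. Ring B is closed early, off the main line, by lactonisation of a γ-bromo-β-keto ester (step 18). The key step and all later steps close no ring.

Key step: step 7

Assumption: apart from its two silyl groups, compound 13 is C2-symmetric. The TBS-bearing terminus is therefore taken as C12 (unmasked first, for the diene) and the TBDPS-bearing terminus as C6 (unmasked second, for the tetronate).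

**Step 1**
Reactants: 1 methyl (R)-3-hydroxy-2-methylpropanoate
Product: 2 methyl (R)-3-(tert-butyldimethylsilyloxy)-2-methylpropanoate
Conditions: TBSCl, imidazole, CH2Cl2, 0 °C → rt
Reagents that add atoms: tert-butyldimethylsilyl chloride, CC(C)(C)[Si](C)(C)Cl
Why: Imidazole-promoted silylation of a primary alcohol is too weakly basic to enolise the ester, so the stereocentre is untouched.

**Step 2**
Reactants: 2 methyl (R)-3-(tert-butyldimethylsilyloxy)-2-methylpropanoate
Product: 3 (S)-3-(tert-butyldimethylsilyloxy)-2-methylpropan-1-ol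
Conditions: i-Bu2AlH (2.2 equiv), CH2Cl2, −78 → 0 °C
Reagents that add atoms: none
Why: Hydride reduction of the ester with i-Bu2AlH gives the primary alcohol without touching the silyl ether or enolising the ester, so the stereocentre is kept (the descriptor becomes S only because CH2OSi now outranks CH2OH).

**Step 3**
Reactants: 3 (S)-3-(tert-butyldimethylsilyloxy)-2-methylpropan-1-ol
Product: 4 (R)-tert-butyl(3-iodo-2-methylpropoxy)dimethylsilane
Conditions: I2, PPh3, imidazole, CH2Cl2, 0 °C → rt
Reagents that add atoms: iodine, II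
Why: In this Appel-type iodination, iodide displaces the alkoxyphosphonium group by SN2 at the primary carbon next to, not at, the stereocentre, and imidazole keeps the medium non-acidic for the TBS ether.

**Step 4**
Reactants: 1 methyl (R)-3-hydroxy-2-methylpropanoate
Product: 5 methyl (R)-3-(tert-butyldiphenylsilyloxy)-2-methylpropanoate
Conditions: TBDPSCl, imidazole, CH2Cl2, 0 °C → rt
Reagents that add atoms: tert-butyldiphenylsilyl chloride, CC(C)(C)[Si](Cl)(c1ccccc1)c1ccccc1
Why: This is the same imidazole-promoted silylation as step 1, installing the more acid-stable silyl group on the second arm.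

**Step 5**
Reactants: 5 methyl (R)-3-(tert-butyldiphenylsilyloxy)-2-methylpropanoate
Product: 6 (S)-3-(tert-butyldiphenylsilyloxy)-2-methylpropan-1-ol
Conditions: i-Bu2AlH (2.2 equiv), CH2Cl2, −78 → 0 °C
Reagents that add atoms: none
Why: Ester reduction as in step 2 leaves the stereocentre geometrically unchanged.

**Step 6**
Reactants: 6 (S)-3-(tert-butyldiphenylsilyloxy)-2-methylpropan-1-ol
Product: 7 (R)-tert-butyl(3-iodo-2-methylpropoxy)diphenylsilane
Conditions: I2, PPh3, imidazole, CH2Cl2, 0 °C → rt
Reagents that add atoms: iodine, II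
Why: Appel-type iodination as in step 3 proceeds by SN2 at the primary carbon only.

**Step 7**
Reactants: 8 1,3-dithiane; 4 (R)-tert-butyl(3-iodo-2-methylpropoxy)dimethylsilane; 7 (R)-tert-butyl(3-iodo-2-methylpropoxy)diphenylsilane
Product: 12 2-[(2S)-3-(tert-butyldimethylsilyloxy)-2-methylpropyl]-2-[(2S)-3-(tert-butyldiphenylsilyloxy)-2-methylpropyl]-1,3-dithiane, via 2-lithio-1,3-dithiane 9 (not isolated), via monoalkylated dithiane 10 (not isolated), via lithiated monoalkyl dithiane 11 (not isolated)
Conditions: 8 (1.05 equiv), n-BuLi (1.05 equiv), THF, −30 °C; 4 (1.0 equiv), −78 → 0 °C; then HMPA (10 vol %), t-BuLi (1.1 equiv), −78 °C; 7 (1.15 equiv), −78 → −20 °C; one flask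
Reagents that add atoms: none
Why: n-BuLi takes the C2 proton of 8 and carbanion 9 displaces iodide from 4 by SN2 (bond C9–C10), after which t-BuLi in THF/HMPA takes the remaining C2 proton of 10 and the tertiary carbanion 11 displaces iodide from 7 (bond C8–C9). The closest known reaction type is the Corey–Seebach dithiane umpolung in its sequential bis-alkylation form with primary iodides. No ring is closed and no stereocentre is created; C7 and C11 lie one carbon away from the reacting CH2I groups and carry no acidic hydrogen, so both pass through unchanged. The step needs substitution to outrun β-hydrogen abstraction at two β-branched primary iodides, which is secured by a polarisable sulfur-stabilised carbanion, an iodide leaving group and HMPA-loosened ion pairing at low temperature. Iodide 4 must be fully consumed before t-BuLi is added, so that no lithium–iodine exchange occurs, and the TBS group should stay on oxygen because in HMPA the Brook equilibrium lies on the side of the O-silyl dithianyl carbanion. Because the two arms carry silyl ethers of unequal acid lability, the ends of the otherwise symmetric chain can later be addressed one at a time without monoprotecting a symmetric diol.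

**Step 8**
Reactants: 12 2,2-dialkyl-1,3-dithiane
Product: 13 (2S,6S)-1-(tert-butyldimethylsilyloxy)-7-(tert-butyldiphenylsilyloxy)-2,6-dimethylheptane
Conditions: Raney Ni (W-2, excess), EtOH, reflux
Reagents that add atoms: none
Why: Raney Ni hydrogenolysis of both C–S bonds (Mozingo-type desulfurisation) turns the dithiane carbon into the C9 methylene, and it is run at this stage because the substrate still holds no alkene or furan that nickel could saturate.

**Step 9**
Reactants: 13 (2S,6S)-1-(tert-butyldimethylsilyloxy)-7-(tert-butyldiphenylsilyloxy)-2,6-dimethylheptane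
Product: 14 (2S,6S)-7-(tert-butyldiphenylsilyloxy)-2,6-dimethylheptan-1-ol
Conditions: camphorsulfonic acid (10 mol %), MeOH/CH2Cl2 1:1, 0 °C
Reagents that add atoms: none
Why: Acid-catalysed methanolysis of silyl ethers is governed by bulk and electron demand at silicon, so the primary TBS ether should be solvolysed well before the primary TBDPS ether.

**Step 10**
Reactants: 14 (2S,6S)-7-(tert-butyldiphenylsilyloxy)-2,6-dimethylheptan-1-ol
Product: 15 (2S,6S)-7-(tert-butyldiphenylsilyloxy)-2,6-dimethylheptanal
Conditions: Dess–Martin periodinane, CH2Cl2, 0 °C → rt; used crude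
Reagents that add atoms: none
Why: Dess–Martin oxidation stops at the aldehyde under base-free conditions, so the α-methyl stereocentre (C11) should not epimerise.

**Step 11**
Reactants: 15 (2S,6S)-7-(tert-butyldiphenylsilyloxy)-2,6-dimethylheptanal
Product: 16 tert-butyl{[(2S,6S,7E)-8-iodo-2,6-dimethyloct-7-en-1-yl]oxy}diphenylsilane
Conditions: CrCl2 (6 equiv), CHI3 (2 equiv), THF/dioxane, 0 °C → rt
Reagents that add atoms: iodoform, IC(I)I
Why: In the Takai olefination the geminal dichromium species from CHI3 and CrCl2 adds to the aldehyde and eliminates to the E-iodoalkene, a preference reinforced by α-branching, and the reagent is non-basic so C11 is preserved.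

**Step 12**
Reactants: 17 3-furanmethanol
Product: 18 3-(bromomethyl)furan
Conditions: PBr3 (0.4 equiv), Et2O, 0 °C; kept as a cold ethereal solution and used at once
Reagents that add atoms: phosphorus tribromide, BrP(Br)Br
Why: PBr3 bromination through the phosphite ester is the standard access to this reactive benzylic-type bromide and avoids the strong acid that would degrade the furan.

**Step 13**
Reactants: 18 3-(bromomethyl)furan; 19 4-bromo-1-(trimethylsilyl)but-1-yne
Product: 21 [5-(furan-3-yl)pent-1-yn-1-yl]trimethylsilane, via 4-(trimethylsilyl)but-3-yn-1-ylmagnesium bromide 20 (not isolated)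
Conditions: 19, Mg, THF, rt → 40 °C; then 18, Li2CuCl4 (5 mol %), THF, −20 → 0 °C
Reagents that add atoms: none
Why: Copper-catalysed (Kochi-type) coupling of an alkyl Grignard reagent with a benzylic-type bromide forms C17–C18, and the TMS cap removes the acidic alkyne hydrogen that would quench the Grignard reagent.

**Step 14**
Reactants: 21 [5-(furan-3-yl)pent-1-yn-1-yl]trimethylsilane
Product: 22 3-(pent-4-yn-1-yl)furan
Conditions: K2CO3 (0.2 equiv), MeOH, rt
Reagents that add atoms: none
Why: Methoxide-catalysed protodesilylation of an alkynylsilane is mild and leaves the furan untouched.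

**Step 15**
Reactants: 22 3-(pent-4-yn-1-yl)furan; 16 (E)-vinyl iodide
Product: 24 tert-butyl{[(2S,6S,7E,9E)-13-(furan-3-yl)-2,6,10-trimethyltrideca-7,9-dien-1-yl]oxy}diphenylsilane, via (E)-alkenyldimethylalane 23 (not isolated)
Conditions: 22 (1.5 equiv), Me3Al (3 equiv), Cp2ZrCl2 (0.3 equiv), CH2Cl2, 0 °C → rt; volatiles removed in vacuo; then 16, Pd(PPh3)4 (5 mol %), ZnCl2 (co-catalyst), THF, rt
Reagents that add atoms: trimethylaluminium, C[Al](C)C
Why: Zirconium-catalysed methylalumination adds CH3 and Al syn across the terminal alkyne with Al on the terminal carbon, which fixes the 14E geometry, and the Negishi coupling with the E-iodide forms C13–C14 with retention at both sp2 carbons.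

**Step 16**
Reactants: 24 TBDPS-protected dienyl furan
Product: 25 (2S,6S,7E,9E)-13-(furan-3-yl)-2,6,10-trimethyltrideca-7,9-dien-1-ol
Conditions: TBAF (1.5 equiv), THF, rt
Reagents that add atoms: none
Why: Fluoride-driven cleavage of the Si–O bond is orthogonal to the diene and the furan.

**Step 17**
Reactants: 25 (2S,6S,7E,9E)-13-(furan-3-yl)-2,6,10-trimethyltrideca-7,9-dien-1-ol
Product: 26 (2S,6S,7E,9E)-13-(furan-3-yl)-2,6,10-trimethyltrideca-7,9-dienal
Conditions: Dess–Martin periodinane, CH2Cl2, 0 °C → rt; used crude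
Reagents that add atoms: none
Why: Dess–Martin oxidation is chemoselective for the alcohol over the diene and furan, and being base-free it should keep the α-methyl stereocentre (C7) intact.

**Step 18**
Reactants: 27 ethyl 2-methylacetoacetate
Product: 29 4-hydroxy-3-methylfuran-2(5H)-one (3-methyltetronic acid), via ethyl 4-bromo-2-methyl-3-oxobutanoate 28 (not isolated)
Conditions: Br2 (1.0 equiv), CHCl3, 0 °C → rt, 16 h; concentrate; neat, aq. HBr (cat.), 100–110 °C
Reagents that add atoms: none
Why: In this classical tetronic acid synthesis, bromination under HBr-equilibrating conditions places bromine on the terminal C4, and on heating the ester carbonyl oxygen displaces it in a 5-exo-tet closure of ring B, with bromide removing the ethyl group.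

**Step 19**
Reactants: 29 4-hydroxy-3-methylfuran-2(5H)-one
Product: 30 4-methoxy-3-methylfuran-2(5H)-one
Conditions: Me2SO4 (1.1 equiv), K2CO3, acetone, reflux
Reagents that add atoms: dimethyl sulfate, COS(=O)(=O)OC
Why: The tetronate anion reacts with the hard electrophile dimethyl sulfate at O4 rather than at the already substituted C3, giving the vinylogous methyl ester.

**Step 20**
Reactants: 30 4-methoxy-3-methylfuran-2(5H)-one; 26 (2S,6S,7E,9E)-13-(furan-3-yl)-2,6,10-trimethyltrideca-7,9-dienal
Product: 32 5-[(2S,6S,7E,9E)-13-(furan-3-yl)-1-hydroxy-2,6,10-trimethyltrideca-7,9-dien-1-yl]-4-methoxy-3-methylfuran-2(5H)-one (mixture of C5/C6 epimers), via lithium 4-methoxy-3-methylfuran-2-olate 31 (not isolated)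
Conditions: 30, LiN(i-Pr)2 (LDA, 1.1 equiv), THF, −78 °C; then 26, −78 °C; then AcOH, −78 °C
Reagents that add atoms: none
Why: In this aldol addition of a metallated tetronate, LDA removes a C5 proton to give an aromatic 2-furanolate that adds through C5 to the aldehyde at −78 °C faster than it can enolise it, and the two new stereocentres (C5, C6) need no control because step 21 erases both.

**Step 21**
Reactants: 32 aldol adduct
Product: 34 (5Z)-5-[(2S,6S,7E,9E)-13-(furan-3-yl)-2,6,10-trimethyltrideca-7,9-dien-1-ylidene]-4-methoxy-3-methylfuran-2(5H)-one, via C6 mesylate 33 (not isolated)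
Conditions: MsCl, Et3N, CH2Cl2, 0 °C; then DBU (1.5 equiv), 0 °C → rt
Reagents that add atoms: none
Why: After mesylation, DBU triggers an E1cB elimination through the planar C5 furanolate, so both epimer series converge, and the Z-ylidene is favoured because the E isomer would press the C7 substituent against the 4-methoxy group (allylic strain).

**Step 22**
Reactants: 34 (Z)-ylidene methyl tetronate
Product: 36 (5Z)-5-[(2S,6S,7E,9E)-13-(furan-3-yl)-2,6,10-trimethyltrideca-7,9-dien-1-ylidene]-4-hydroxy-3-methylfuran-2(5H)-one (target), via lithium tetronate 35 (not isolated)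
Conditions: n-PrSLi (from n-PrSH and n-BuLi, 3 equiv), HMPA, rt; then cold 0.5 M HCl
Reagents that add atoms: none
Why: The soft thiolate attacks the O-methyl carbon of the vinylogous ester by SN2 and expels the resonance-stabilised tetronate, whose negative charge then protects C7 and the ylidene from further base chemistry until protonation on work-up.

**Compound list**

| No. | Name | SMILES | Role |
|---|---|---|---|
| 1 | methyl (R)-3-hydroxy-2-methylpropanoate | OC[C@@H](C)C(=O)OC | starting material |
| 2 | methyl (R)-3-(tert-butyldimethylsilyloxy)-2-methylpropanoate | CC(C)(C)[Si](C)(C)OC[C@@H](C)C(=O)OC | intermediate |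
| 3 | (S)-3-(tert-butyldimethylsilyloxy)-2-methylpropan-1-ol | CC(C)(C)[Si](C)(C)OC[C@@H](C)CO | intermediate |
| 4 | (R)-tert-butyl(3-iodo-2-methylpropoxy)dimethylsilane | CC(C)(C)[Si](C)(C)OC[C@@H](C)CI | intermediate |
| 5 | methyl (R)-3-(tert-butyldiphenylsilyloxy)-2-methylpropanoate | CC(C)(C)[Si](c1ccccc1)(c1ccccc1)OC[C@@H](C)C(=O)OC | intermediate |
| 6 | (S)-3-(tert-butyldiphenylsilyloxy)-2-methylpropan-1-ol | CC(C)(C)[Si](c1ccccc1)(c1ccccc1)OC[C@@H](C)CO | intermediate |
| 7 | (R)-tert-butyl(3-iodo-2-methylpropoxy)diphenylsilane | CC(C)(C)[Si](c1ccccc1)(c1ccccc1)OC[C@@H](C)CI | intermediate |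
| 8 | 1,3-dithiane | C1CSCSC1 | starting material |
| 9 | 2-lithio-1,3-dithiane | [Li]C1SCCCS1 | intermediate |
| 10 | (S)-tert-butyl[3-(1,3-dithian-2-yl)-2-methylpropoxy]dimethylsilane | CC(C)(C)[Si](C)(C)OC[C@@H](C)CC1SCCCS1 | intermediate |
| 11 | 2-lithio derivative of 10 | CC(C)(C)[Si](C)(C)OC[C@@H](C)CC1([Li])SCCCS1 | intermediate |
| 12 | 2-[(2S)-3-(tert-butyldimethylsilyloxy)-2-methylpropyl]-2-[(2S)-3-(tert-butyldiphenylsilyloxy)-2-methylpropyl]-1,3-dithiane | CC(C)(C)[Si](C)(C)OC[C@@H](C)CC1(C[C@H](C)CO[Si](c2ccccc2)(c2ccccc2)C(C)(C)C)SCCCS1 | intermediate |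
| 13 | (2S,6S)-1-(tert-butyldimethylsilyloxy)-7-(tert-butyldiphenylsilyloxy)-2,6-dimethylheptane | CC(C)(C)[Si](C)(C)OC[C@@H](C)CCC[C@H](C)CO[Si](c1ccccc1)(c1ccccc1)C(C)(C)C | intermediate |
| 14 | (2S,6S)-7-(tert-butyldiphenylsilyloxy)-2,6-dimethylheptan-1-ol | OC[C@@H](C)CCC[C@H](C)CO[Si](c1ccccc1)(c1ccccc1)C(C)(C)C | intermediate |
| 15 | (2S,6S)-7-(tert-butyldiphenylsilyloxy)-2,6-dimethylheptanal | O=C[C@@H](C)CCC[C@H](C)CO[Si](c1ccccc1)(c1ccccc1)C(C)(C)C | intermediate |
| 16 | tert-butyl{[(2S,6S,7E)-8-iodo-2,6-dimethyloct-7-en-1-yl]oxy}diphenylsilane | I/C=C/[C@@H](C)CCC[C@H](C)CO[Si](c1ccccc1)(c1ccccc1)C(C)(C)C | intermediate |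
| 17 | 3-furanmethanol | OCc1ccoc1 | starting material |
| 18 | 3-(bromomethyl)furan | BrCc1ccoc1 | intermediate |
| 19 | 4-bromo-1-(trimethylsilyl)but-1-yne | C[Si](C)(C)C#CCCBr | starting material |
| 20 | 4-(trimethylsilyl)but-3-yn-1-ylmagnesium bromide | C[Si](C)(C)C#CCC[Mg]Br | intermediate |
| 21 | [5-(furan-3-yl)pent-1-yn-1-yl]trimethylsilane | C[Si](C)(C)C#CCCCc1ccoc1 | intermediate |
| 22 | 3-(pent-4-yn-1-yl)furan | C#CCCCc1ccoc1 | intermediate |
| 23 | [(1E)-5-(furan-3-yl)-2-methylpent-1-en-1-yl]dimethylalane | C[Al](C)/C=C(\C)CCCc1ccoc1 | intermediate |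
| 24 | tert-butyl{[(2S,6S,7E,9E)-13-(furan-3-yl)-2,6,10-trimethyltrideca-7,9-dien-1-yl]oxy}diphenylsilane | CC(C)(C)[Si](c1ccccc1)(c1ccccc1)OC[C@@H](C)CCC[C@H](C)/C=C/C=C(\C)CCCc1ccoc1 | intermediate |
| 25 | (2S,6S,7E,9E)-13-(furan-3-yl)-2,6,10-trimethyltrideca-7,9-dien-1-ol | OC[C@@H](C)CCC[C@H](C)/C=C/C=C(\C)CCCc1ccoc1 | intermediate |
| 26 | (2S,6S,7E,9E)-13-(furan-3-yl)-2,6,10-trimethyltrideca-7,9-dienal | O=C[C@@H](C)CCC[C@H](C)/C=C/C=C(\C)CCCc1ccoc1 | intermediate |
| 27 | ethyl 2-methylacetoacetate | CCOC(=O)C(C)C(C)=O | starting material |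
| 28 | ethyl 4-bromo-2-methyl-3-oxobutanoate (racemic, enolisable) | CCOC(=O)C(C)C(=O)CBr | intermediate |
| 29 | 4-hydroxy-3-methylfuran-2(5H)-one | CC1=C(O)COC1=O | intermediate |
| 30 | 4-methoxy-3-methylfuran-2(5H)-one | COC1=C(C)C(=O)OC1 | intermediate |
| 31 | lithium 4-methoxy-3-methylfuran-2-olate | [Li+].[O-]c1occ(OC)c1C | intermediate |
| 32 | 5-[(2S,6S,7E,9E)-13-(furan-3-yl)-1-hydroxy-2,6,10-trimethyltrideca-7,9-dien-1-yl]-4-methoxy-3-methylfuran-2(5H)-one (C5/C6 epimers) | COC1=C(C)C(=O)OC1C(O)[C@@H](C)CCC[C@H](C)/C=C/C=C(\C)CCCc1ccoc1 | intermediate |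
| 33 | methanesulfonate of 32 (C5/C6 epimers) | COC1=C(C)C(=O)OC1C(OS(C)(=O)=O)[C@@H](C)CCC[C@H](C)/C=C/C=C(\C)CCCc1ccoc1 | intermediate |
| 34 | (5Z)-5-[(2S,6S,7E,9E)-13-(furan-3-yl)-2,6,10-trimethyltrideca-7,9-dien-1-ylidene]-4-methoxy-3-methylfuran-2(5H)-one | CC1=C(OC)/C(=C/[C@@H](C)CCC[C@H](C)/C=C/C=C(\C)CCCc2ccoc2)OC1=O | intermediate |
| 35 | lithium salt of 36 (lithium tetronate) | [Li+].CC1=C([O-])/C(=C/[C@@H](C)CCC[C@H](C)/C=C/C=C(\C)CCCc2ccoc2)OC1=O | intermediate |
| 36 | (5Z)-5-[(2S,6S,7E,9E)-13-(furan-3-yl)-2,6,10-trimethyltrideca-7,9-dien-1-ylidene]-4-hydroxy-3-methylfuran-2(5H)-one | CC1=C(O)/C(=C/[C@@H](C)CCC[C@H](C)/C=C/C=C(\C)CCCc2ccoc2)OC1=O | target |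

**Total step count:** 22
**Longest linear sequence:** 14 steps (1, 2, 3, 7, 8, 9, 10, 11, 15, 16, 17, 20, 21, 22)

**Steps most likely to fail**

**1. Step 7.**
- Risk: the hindered tertiary carbanion may attack the β-branched iodide too slowly. β-Hydrogen abstraction, protonation on warming, or lithium–iodine exchange with leftover t-BuLi would then consume the partners.
- Fallback: a sulfone linchpin built in separate operations. It sets out from 4 and 7 and returns at 13, replacing steps 7 and 8.
- Methyl phenyl sulfone is lithiated (n-BuLi, THF/HMPA, −78 °C) and alkylated with 4 to give tert-butyldimethyl{[(2S)-2-methyl-4-(phenylsulfonyl)butyl]oxy}silane F1.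
- Deprotonation of this sulfone with n-BuLi gives a secondary, far less crowded carbanion. Alkylation with 7 gives (2S,6S)-1-(tert-butyldimethylsilyloxy)-7-(tert-butyldiphenylsilyloxy)-2,6-dimethyl-4-(phenylsulfonyl)heptane F2, whose C4 epimers are of no consequence.
- Reductive desulfonylation (Na/Hg, Na2HPO4, MeOH) should then deliver 13.

**2. Step 15.**
- Risk: in the one-flask sequence the alane cannot be purified. Methyl transfer from residual Me3Al to the vinyl iodide, homocoupling, or carry-over of the regioisomeric alane may erode the coupling.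
- Fallback: a Suzuki–Miyaura union of two isolated partners with the polarity reversed. It sets out from 23 (made from 22 as in step 15) and from 15, and returns at 24, replacing steps 11 and 15.
- Alane 23 is quenched with I2 to give 3-[(4E)-5-iodo-4-methylpent-4-en-1-yl]furan F3, which can be purified.
- Aldehyde 15 is homologated with the Ohira–Bestmann reagent (K2CO3, MeOH) to tert-butyl{[(2S,6S)-2,6-dimethyloct-7-yn-1-yl]oxy}diphenylsilane F4.
- Hydroboration with pinacolborane (Cp2ZrHCl cat.) gives the pinacol (1E,3S,7S)-8-(tert-butyldiphenylsilyloxy)-3,7-dimethyloct-1-en-1-ylboronate F5.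
- Coupling of the iodide and the boronate with Pd(dppf)Cl2 and K3PO4 in DMF/H2O at rt should give 24 with retention at both alkenes.

**3. Step 22.**
- Risk: reversible conjugate addition of the thiolate to the ylidene may scramble the C5=C6 geometry. The basic medium may also epimerise C7 before the methyl group has left.
- Fallback: a fluoride-labile O-protecting group in place of methyl. It sets out from 29 and 26 and returns at 36, replacing steps 19 to 22.
- Mitsunobu etherification of 29 with 2-(trimethylsilyl)ethanol (PPh3, DIAD, THF) gives 3-methyl-4-[2-(trimethylsilyl)ethoxy]furan-2(5H)-one F6.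
- Deprotonation with LDA and addition to 26 as in step 20 gives the aldol adduct 5-[(2S,6S,7E,9E)-13-(furan-3-yl)-1-hydroxy-2,6,10-trimethyltrideca-7,9-dien-1-yl]-3-methyl-4-[2-(trimethylsilyl)ethoxy]furan-2(5H)-one F7.
- Treatment with MsCl/Et3N gives its methanesulfonate F8, and DBU eliminates it to (5Z)-5-[(2S,6S,7E,9E)-13-(furan-3-yl)-2,6,10-trimethyltrideca-7,9-dien-1-ylidene]-3-methyl-4-[2-(trimethylsilyl)ethoxy]furan-2(5H)-one F9.
- TBAF in THF at 0 °C followed by mild acidic work-up should then fragment the silylethyl group and release 36.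

**Further compounds**
F1 | step 7 | tert-butyldimethyl{[(2S)-2-methyl-4-(phenylsulfonyl)butyl]oxy}silane | CC(C)(C)[Si](C)(C)OC[C@@H](C)CCS(=O)(=O)c1ccccc1
F2 | step 7 | (2S,6S)-1-(tert-butyldimethylsilyloxy)-7-(tert-butyldiphenylsilyloxy)-2,6-dimethyl-4-(phenylsulfonyl)heptane | CC(C)(C)[Si](C)(C)OC[C@@H](C)CC(C[C@H](C)CO[Si](c1ccccc1)(c1ccccc1)C(C)(C)C)S(=O)(=O)c1ccccc1
F3 | step 15 | 3-[(4E)-5-iodo-4-methylpent-4-en-1-yl]furan | I/C=C(\C)CCCc1ccoc1
F4 | step 15 | tert-butyl{[(2S,6S)-2,6-dimethyloct-7-yn-1-yl]oxy}diphenylsilane | C#C[C@@H](C)CCC[C@H](C)CO[Si](c1ccccc1)(c1ccccc1)C(C)(C)C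
F5 | step 15 | pinacol (1E,3S,7S)-8-(tert-butyldiphenylsilyloxy)-3,7-dimethyloct-1-en-1-ylboronate | CC1(C)OB(/C=C/[C@@H](C)CCC[C@H](C)CO[Si](c2ccccc2)(c2ccccc2)C(C)(C)C)OC1(C)C
F6 | step 22 | 3-methyl-4-[2-(trimethylsilyl)ethoxy]furan-2(5H)-one | CC1=C(OCC[Si](C)(C)C)COC1=O
F7 | step 22 | 5-[(2S,6S,7E,9E)-13-(furan-3-yl)-1-hydroxy-2,6,10-trimethyltrideca-7,9-dien-1-yl]-3-methyl-4-[2-(trimethylsilyl)ethoxy]furan-2(5H)-one | CC1=C(OCC[Si](C)(C)C)C(OC1=O)C(O)[C@@H](C)CCC[C@H](C)/C=C/C=C(\C)CCCc1ccoc1
F8 | step 22 | methanesulfonate of F7 | CC1=C(OCC[Si](C)(C)C)C(OC1=O)C(OS(C)(=O)=O)[C@@H](C)CCC[C@H](C)/C=C/C=C(\C)CCCc1ccoc1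
F9 | step 22 | (5Z)-5-[(2S,6S,7E,9E)-13-(furan-3-yl)-2,6,10-trimethyltrideca-7,9-dien-1-ylidene]-3-methyl-4-[2-(trimethylsilyl)ethoxy]furan-2(5H)-one | CC1=C(OCC[Si](C)(C)C)/C(=C/[C@@H](C)CCC[C@H](C)/C=C/C=C(\C)CCCc2ccoc2)OC1=O
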